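The route rests on disconnecting the C1'–C2' bond of the side chain on C6 of the coumarin (2H-chromen-2-one) benzene ring. The benzylic carbinol C1' is a latent formyl carbon, and the syn relationship between O1'–H and the isovalerate on O2' is the retron of a γ-acyloxy-methallyl addition. One chromium-catalysed asymmetric Nozaki–Hiyama–Kishi reaction joins 6-formyl-7-methoxycoumarin to an allyl chloride that already carries the ester, setting C1' and C2' and placing the acyl group on the inner oxygen without any selective acylation. The precursor pair is the achiral aldehyde and an E/Z enol-ester allyl chloride; radical Markovnikov hydration of the isopropenyl group then supplies O3'.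

Key step: step 4

Assumption: C1'–C3' are the side-chain carbons counted from the ring, and the (S,S)-salen ligand is taken as the antipode that directs Si-face attack on the formyl group; the sense is to be confirmed on the first run and the (R,R)-ligand used if it proves opposite.

Step 1
Reactants: 1 5-bromo-2-hydroxy-4-methoxybenzaldehyde; 2 ethyl (triphenylphosphoranylidene)acetate
Product: 4 6-bromo-7-methoxycoumarin, via ethyl (E)-3-(5-bromo-2-hydroxy-4-methoxyphenyl)prop-2-enoate 3 (not isolated)
Conditions: PhNEt2, reflux (about 215 °C)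
Reagents that add atoms: none
Why: Wittig olefination of the salicylaldehyde with the stabilised ylide gives the o-hydroxycinnamate 3, which at the reflux temperature of N,N-diethylaniline isomerises from E to Z and lactonises with loss of ethanol, so the pyranone ring should close in the same pot while the aryl bromide and methyl ether are spectators.

Step 2
Reactants: 4 6-bromo-7-methoxycoumarin; 5 carbon monoxide
Product: 6 6-formyl-7-methoxycoumarin (7-methoxy-2-oxo-2H-chromene-6-carbaldehyde)
Conditions: Pd(OAc)2 (cat.), di(1-adamantyl)-n-butylphosphine (cat.), TMEDA, CO/H2 (1:1, 5 bar), toluene, 100 °C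
Reagents that add atoms: none
Why: Palladium-catalysed reductive carbonylation (formylation) of an aryl bromide, in which oxidative addition, CO insertion and hydrogenolysis of the aroylpalladium by H2 (HBr taken up by the amine) should deliver the aldehyde, the bulky electron-rich phosphine favouring CO insertion over hydrodebromination and the CO atmosphere suppressing hydrogenation of the C3–C4 enoate.

Step 3
Reactants: 7 methacrolein; 8 isovaleryl chloride
Product: 9 3-chloro-2-methylprop-1-enyl 3-methylbutanoate (E/Z mixture)
Conditions: ZnCl2 (cat.), CH2Cl2, −20 °C to rt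
Reagents that add atoms: none
Why: Lewis-acid-catalysed addition of an acyl chloride across an enal: ZnCl2 promotes O-acylation of the carbonyl and delivery of chloride to the terminal carbon (directly or by allylic 1,3-shift of a first-formed 1-chloroallyl ester), giving the 3-chloropropenyl ester as an E/Z mixture, which is tolerable because the next step is stereoconvergent.

Step 4
Reactants: 6 6-formyl-7-methoxycoumarin; 9 3-chloro-2-methylprop-1-enyl 3-methylbutanoate (1.5 equiv)
Product: 11 (1R,2R)-1-hydroxy-1-(7-methoxy-2-oxo-2H-chromen-6-yl)-3-methylbut-3-en-2-yl 3-methylbutanoate, via (1R,2R)-1-(7-methoxy-2-oxo-2H-chromen-6-yl)-3-methyl-1-(trimethylsilyloxy)but-3-en-2-yl 3-methylbutanoate 10 (not isolated)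
Conditions: CrCl3 (10 mol%), (S,S)-N,N'-bis(3,5-di-tert-butylsalicylidene)-1,2-cyclohexanediamine (10 mol%), Et3N (20 mol%), Mn powder, Me3SiCl, MeCN, rt; then 10% aq. citric acid, MeOH, 0 °C
Reagents that add atoms: chlorotrimethylsilane, C[Si](C)(C)Cl (its Me3Si group is carried only by 10 and is lost on work-up)
Why: Chromium(II)–salen, regenerated by manganese, reduces the allylic C–Cl bond of 9 in two one-electron steps to a γ-acyloxy-methallylchromium(III) whose E and Z forms (and any 1-chloroallyl regioisomer) interconvert by 1,3-metal shift with chromium on the CH2 terminus, so the acyloxy-bearing γ-carbon bonds to the formyl carbon of 6 (C1'–C2'), and Me3SiCl silylates the chromium alkoxide, which turns the catalyst over and blocks O2'-to-O1' acyl transfer. The closest known reaction is the catalytic enantioselective Nozaki–Hiyama–Kishi α-hydroxyallylation of aldehydes with 3-halopropenyl esters, which gives syn alkene-diol monoesters; the 2-methyl isovalerate donor is a new member of that donor class. No ring is closed. C1' and C2' are both set here: the syn relation should follow from an open antiperiplanar transition state enforced by the coordinatively saturated salen complex (the aldehyde being activated by a second Lewis-acidic centre), and the absolute sense (Si-face attack on the formyl group, giving 1R,2R) from the ligand antipode. The step needs γ-regioselectivity, syn diastereoselectivity and facial selectivity, secured respectively by the primary C–Cr bond, the open transition state that is indifferent to donor geometry, and the chiral ligand; the non-enolisable aryl aldehyde, the lactone, the C3–C4 enoate and the isovalerate are inert to organochromium(III).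

Step 5
Reactants: 11 (1R,2R)-1-hydroxy-1-(7-methoxy-2-oxo-2H-chromen-6-yl)-3-methylbut-3-en-2-yl 3-methylbutanoate
Product: 12 (1R,2S)-1,3-dihydroxy-1-(7-methoxy-2-oxo-2H-chromen-6-yl)-3-methylbutan-2-yl 3-methylbutanoate (CNP0260807.1)
Conditions: Co(acac)2 (cat.), PhSiH3, O2 (1 atm), THF, rt; then aq. Na2S2O3
Reagents that add atoms: dioxygen, O=O
Why: Mukaiyama hydration: a cobalt hydride from Co(acac)2 and PhSiH3 transfers a hydrogen atom to the CH2 terminus of the electron-rich 1,1-disubstituted alkene, the tertiary C3' radical is trapped by O2 and the peroxide reduced to the alcohol, so O3' arrives with Markovnikov regiochemistry without any cation that could form an acyloxonium ion from the O2' ester, no stereocentre is created (C3' bears two methyls) and C1' and C2' are untouched.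

Compound list
1 | 5-bromo-2-hydroxy-4-methoxybenzaldehyde | COc1cc(O)c(C=O)cc1Br | starting material
2 | ethyl (triphenylphosphoranylidene)acetate | CCOC(=O)C=P(c1ccccc1)(c1ccccc1)c1ccccc1 | starting material
3 | ethyl (E)-3-(5-bromo-2-hydroxy-4-methoxyphenyl)prop-2-enoate | CCOC(=O)/C=C/c1cc(Br)c(OC)cc1O | intermediate
4 | 6-bromo-7-methoxycoumarin (6-bromo-7-methoxy-2H-chromen-2-one) | COc1cc2oc(=O)ccc2cc1Br | intermediate
5 | carbon monoxide | [C-]#[O+] | starting material
6 | 6-formyl-7-methoxycoumarin (7-methoxy-2-oxo-2H-chromene-6-carbaldehyde) | COc1cc2oc(=O)ccc2cc1C=O | intermediate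
7 | methacrolein (2-methylprop-2-enal) | CC(=C)C=O | starting material
8 | isovaleryl chloride (3-methylbutanoyl chloride) | CC(C)CC(=O)Cl | starting material
9 | 3-chloro-2-methylprop-1-enyl 3-methylbutanoate, E/Z mixture | CC(C)CC(=O)OC=C(C)CCl | intermediate
10 | (1R,2R)-1-(7-methoxy-2-oxo-2H-chromen-6-yl)-3-methyl-1-(trimethylsilyloxy)but-3-en-2-yl 3-methylbutanoate | COc1cc2oc(=O)ccc2cc1[C@@H](O[Si](C)(C)C)[C@H](OC(=O)CC(C)C)C(C)=C | intermediate
11 | (1R,2R)-1-hydroxy-1-(7-methoxy-2-oxo-2H-chromen-6-yl)-3-methylbut-3-en-2-yl 3-methylbutanoate (syn) | COc1cc2oc(=O)ccc2cc1[C@@H](O)[C@H](OC(=O)CC(C)C)C(C)=C | intermediate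
12 | (1R,2S)-1,3-dihydroxy-1-(7-methoxy-2-oxo-2H-chromen-6-yl)-3-methylbutan-2-yl 3-methylbutanoate | COc1cc2oc(=O)ccc2cc1[C@@H](O)[C@H](OC(=O)CC(C)C)C(C)(C)O | target

Total step count: 5
Longest linear sequence: 4 steps (steps 1, 2, 4 and 5; step 3 is a one-step side branch that makes the allyl donor).

Steps most likely to fail

1. Step 4. The 2-methyl group on the allylchromium may erode the syn preference or the facial selectivity of the open transition state. The electron-rich aryl aldehyde may also undergo reductive pinacol dimerisation under Mn/Me3SiCl, and the ester may migrate from O2' to O1' during desilylation. The fallback sets out from aldehyde 6 and returns at 11, using stoichiometric reagent control through a closed chair transition state. 2-Methylprop-2-en-1-ol is converted with chloromethyl methyl ether and i-Pr2NEt into 3-(methoxymethoxy)-2-methylprop-1-ene F1. Metalation (sec-BuLi, THF, −78 °C), transfer to (−)-B-methoxydiisopinocampheylborane (from (+)-α-pinene) and treatment with BF3·OEt2 generate [(Z)-3-(methoxymethoxy)-2-methylprop-2-en-1-yl]diisopinocampheylborane F2. This reagent should add to the Si face of 6 (the Z-γ-alkoxy geometry gives the syn adduct) and, after ethanolamine work-up, give 6-[(1R,2R)-1-hydroxy-2-(methoxymethoxy)-3-methylbut-3-enyl]-7-methoxycoumarin F3. O1' is silylated (TBSOTf, 2,6-lutidine, CH2Cl2) to 6-[(1R,2R)-1-(tert-butyldimethylsilyloxy)-2-(methoxymethoxy)-3-methylbut-3-enyl]-7-methoxycoumarin F4. The methoxymethyl ether is cleaved (Me2BBr, CH2Cl2, −78 °C; aq. NaHCO3) to 6-[(1R,2R)-1-(tert-butyldimethylsilyloxy)-2-hydroxy-3-methylbut-3-enyl]-7-methoxycoumarin F5. O2' is acylated with isovaleryl chloride 8 (pyridine, DMAP, CH2Cl2) to (1R,2R)-1-(tert-butyldimethylsilyloxy)-1-(7-methoxy-2-oxo-2H-chromen-6-yl)-3-methylbut-3-en-2-yl 3-methylbutanoate F6. HF·pyridine in THF then removes the silyl group under acidic conditions that should not move the ester, giving 11.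

2. Step 5. Hydrogen-atom transfer may also reach the coumarin C3–C4 double bond, the tertiary radical may be reduced to an isopropyl group instead of capturing oxygen, or the hydroperoxide stage may not be fully reduced. The fallback sets out from 11 and returns at 12, replacing the radical hydration by epoxidation and reductive opening. Buffered mCPBA (NaHCO3, CH2Cl2, 0 °C) should epoxidise only the electron-rich 1,1-disubstituted alkene to (1S,2R)-2-hydroxy-2-(7-methoxy-2-oxo-2H-chromen-6-yl)-1-(2-methyloxiran-2-yl)ethyl 3-methylbutanoate F7, as either or both configurations at the oxirane carbon, which later becomes non-stereogenic. LiI/AcOH in THF opens the epoxide at its CH2 carbon to (1R,2S)-1,3-dihydroxy-4-iodo-1-(7-methoxy-2-oxo-2H-chromen-6-yl)-3-methylbutan-2-yl 3-methylbutanoate F8. Radical deiodination (Bu3SnH, AIBN, toluene, 80 °C) then gives 12.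

3. Step 2. Hydrodebromination may outrun CO insertion, or palladium hydride may partly reduce the enoate. The fallback sets out from 4 and returns at 6, installing the formyl carbon as a vinyl group. Stille coupling with tributyl(vinyl)stannane (Pd(PPh3)4, toluene, 100 °C) gives 6-ethenyl-7-methoxycoumarin F9. Lemieux–Johnson cleavage (cat. OsO4, NaIO4, 2,6-lutidine, dioxane/H2O) of the electron-rich styrenyl alkene, which should react in preference to the electron-poor C3–C4 bond, gives 6.

Further compounds
F1 | step 4 | 3-(methoxymethoxy)-2-methylprop-1-ene | COCOCC(C)=C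
F2 | step 4 | [(Z)-3-(methoxymethoxy)-2-methylprop-2-en-1-yl]diisopinocampheylborane (Ipc groups from (+)-α-pinene) | COCO/C=C(/C)CB([C@@H]1C[C@@H]2C[C@H]([C@H]1C)C2(C)C)[C@@H]1C[C@@H]2C[C@H]([C@H]1C)C2(C)C
F3 | step 4 | 6-[(1R,2R)-1-hydroxy-2-(methoxymethoxy)-3-methylbut-3-enyl]-7-methoxycoumarin | COc1cc2oc(=O)ccc2cc1[C@@H](O)[C@H](OCOC)C(C)=C
F4 | step 4 | 6-[(1R,2R)-1-(tert-butyldimethylsilyloxy)-2-(methoxymethoxy)-3-methylbut-3-enyl]-7-methoxycoumarin | COc1cc2oc(=O)ccc2cc1[C@@H](O[Si](C)(C)C(C)(C)C)[C@H](OCOC)C(C)=C
F5 | step 4 | 6-[(1R,2R)-1-(tert-butyldimethylsilyloxy)-2-hydroxy-3-methylbut-3-enyl]-7-methoxycoumarin | COc1cc2oc(=O)ccc2cc1[C@@H](O[Si](C)(C)C(C)(C)C)[C@H](O)C(C)=C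
F6 | step 4 | (1R,2R)-1-(tert-butyldimethylsilyloxy)-1-(7-methoxy-2-oxo-2H-chromen-6-yl)-3-methylbut-3-en-2-yl 3-methylbutanoate | COc1cc2oc(=O)ccc2cc1[C@@H](O[Si](C)(C)C(C)(C)C)[C@H](OC(=O)CC(C)C)C(C)=C
F7 | step 5 | (1S,2R)-2-hydroxy-2-(7-methoxy-2-oxo-2H-chromen-6-yl)-1-(2-methyloxiran-2-yl)ethyl 3-methylbutanoate (oxirane carbon unassigned) | COc1cc2oc(=O)ccc2cc1[C@@H](O)[C@H](OC(=O)CC(C)C)C1(C)CO1
F8 | step 5 | (1R,2S)-1,3-dihydroxy-4-iodo-1-(7-methoxy-2-oxo-2H-chromen-6-yl)-3-methylbutan-2-yl 3-methylbutanoate (C3 unassigned) | COc1cc2oc(=O)ccc2cc1[C@@H](O)[C@H](OC(=O)CC(C)C)C(C)(O)CI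
F9 | step 2 | 6-ethenyl-7-methoxycoumarin | COc1cc2oc(=O)ccc2cc1C=C
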